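The plan cuts ring A–C7 and C8–C9 at once, so that C7–C8 comes from a vinylboron unit. The key step exploits the two-carbon C7–C8 link between ring A (3,4-dimethoxyphenyl) and the C9 hydroxymethyl carbon, with a heteroatom on C8. In one palladium-catalysed operation the aryl group adds to the CH2 terminus while a benzyloxymethyl group shifts from boron to the boron-bearing carbon, giving C8 as a single-enantiomer C–B centre. The precursor is the four-coordinate lithium borate from vinylboronic acid pinacol ester and halide-free benzyloxymethyllithium, met by 3,4-dimethoxyphenyl triflate. Stereoretentive oxidation, SNAr arylation of the C8 oxygen and side-chain extension on ring B follow.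

Key step: step 3

Remarks on the chemistry:
- Atom labels: C7 is the benzylic CH2 on ring A, C8 the oxygen-bearing CH, C9 the CH2OH carbon. Ring B is the 2-methoxy-4-(3-hydroxypropyl)phenoxy ring. The target is (S) at C8, and so are boronate 10 and alcohol 11.
- Assumption: MandyPhos means 1,1′-bis(diphenylphosphino)-2,2′-bis[α-(dimethylamino)benzyl]ferrocene, and the antipode that gives (S)-10 is used. Both antipodes are commercial, and the sense of induction should be confirmed on alcohol 11 before scale-up.
- The C8–O bond made in step 4 is never broken afterwards, so the configuration cannot be scrambled in the endgame.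

Step 1
Reactants: 1 3,4-dimethoxyphenol
Product: 2 3,4-dimethoxyphenyl trifluoromethanesulfonate
Conditions: Tf2O, pyridine, CH2Cl2, 0 °C → rt
Reagents that add atoms: trifluoromethanesulfonic anhydride, O=S(=O)(OS(=O)(=O)C(F)(F)F)C(F)(F)F
Why: O-Sulfonylation of a phenol with triflic anhydride and an amine base is routine and supplies the halide-free aryl electrophile.

Step 2
Reactants: 3 tributyltin hydride; 4 benzyl chloromethyl ether
Product: 6 tributyl[(benzyloxy)methyl]stannane, via tributylstannyllithium 5 (not isolated)
Conditions: LiN(iPr)2, THF, 0 °C; then 4, −78 °C → rt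
Reagents that add atoms: none
Why: Deprotonation of Bu3SnH gives the stannyl anion, which displaces chloride from the chloromethyl ether (SN2 alkylation); purification of 6 removes lithium chloride, so the lithium reagent made from it later is halide-free.

Step 3
Reactants: 6 tributyl[(benzyloxy)methyl]stannane; 7 vinylboronic acid pinacol ester; 2 3,4-dimethoxyphenyl trifluoromethanesulfonate
Product: 10 pinacol (S)-[1-(benzyloxy)-3-(3,4-dimethoxyphenyl)propan-2-yl]boronate, via benzyloxymethyllithium 8 (not isolated), via lithium benzyloxymethyl(vinyl)pinacolatoborate 9 (not isolated)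
Conditions: n-BuLi (0.95 equiv to 6), THF, −78 °C; then 7, −78 °C → rt; then 2, Pd(OAc)2 (2 mol %), MandyPhos (2.4 mol %), THF, 60 °C
Reagents that add atoms: none
Why: Tin–lithium exchange on 6 gives halide-free benzyloxymethyllithium 8, which adds to boron of 7 to form the four-coordinate borate 9. Zerovalent palladium inserts into triflate 2, the cationic divalent arylpalladium binds the vinyl group of 9, the CH2OBn group shifts from boron to C8 anti to palladium as palladium bonds to C7, and reductive elimination then makes the ring A–C7 bond. The closest known reaction type is the palladium/MandyPhos-catalysed enantioselective conjunctive cross-coupling of vinylboron ate complexes with aryl triflates, and a benzyloxymethyl group is known to migrate from boron to carbon in Matteson homologations, although its electron-poor character may slow the shift here. No ring is closed; the C8 stereocentre is set by the chiral bisphosphine on palladium, which selects the vinyl enantioface on which the anti shift takes place. The step needs the metallate shift to outrun direct boron-to-palladium transfer and carbon to migrate in preference to a pinacol oxygen: the non-coordinating triflate keeps palladium cationic and alkene-bound, chloride is excluded by the tin route, and n-BuLi is kept below the amount of 6 so that no butyl borate forms.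

Step 4
Reactants: 10 pinacol (S)-[1-(benzyloxy)-3-(3,4-dimethoxyphenyl)propan-2-yl]boronate
Product: 11 (S)-1-(benzyloxy)-3-(3,4-dimethoxyphenyl)propan-2-ol
Conditions: NaBO3·4H2O, THF/H2O, rt
Reagents that add atoms: sodium perborate (NaBO3·4H2O), [Na+].[O-]OB=O
Why: In this stereospecific organoborane oxidation the peroxide adds to boron and the C8–B bond migrates to oxygen with retention; the mild, nearly neutral perborate should keep β-elimination of benzyloxide from competing.

Step 5
Reactants: 11 (S)-1-(benzyloxy)-3-(3,4-dimethoxyphenyl)propan-2-ol; 12 4-fluoro-3-methoxybenzaldehyde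
Product: 13 4-{[(S)-1-(benzyloxy)-3-(3,4-dimethoxyphenyl)propan-2-yl]oxy}-3-methoxybenzaldehyde
Conditions: NaH, DMF, 0 °C; then 12, 0 °C → rt
Reagents that add atoms: none
Why: Nucleophilic aromatic substitution (SNAr): the sodium alkoxide of 11 displaces fluoride para to the formyl group through a Meisenheimer intermediate, and C8 keeps its configuration because its C–O bond is not touched.

Step 6
Reactants: 13 4-{[(S)-1-(benzyloxy)-3-(3,4-dimethoxyphenyl)propan-2-yl]oxy}-3-methoxybenzaldehyde; 14 triethyl phosphonoacetate
Product: 15 ethyl (E)-3-(4-{[(S)-1-(benzyloxy)-3-(3,4-dimethoxyphenyl)propan-2-yl]oxy}-3-methoxyphenyl)prop-2-enoate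
Conditions: NaH, THF, 0 °C → rt
Reagents that add atoms: none
Why: Horner–Wadsworth–Emmons olefination of a non-enolisable aromatic aldehyde with a stabilised phosphonate anion should give the (E)-cinnamate and adds the two missing carbons of the ring B side chain.

Step 7
Reactants: 15 ethyl (E)-3-(4-{[(S)-1-(benzyloxy)-3-(3,4-dimethoxyphenyl)propan-2-yl]oxy}-3-methoxyphenyl)prop-2-enoate
Product: 16 ethyl 3-(4-{[(S)-1-(3,4-dimethoxyphenyl)-3-hydroxypropan-2-yl]oxy}-3-methoxyphenyl)propanoate
Conditions: H2 (1 atm), Pd/C, EtOAc/EtOH, rt
Reagents that add atoms: none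
Why: Heterogeneous catalytic hydrogenation saturates the cinnamate double bond and hydrogenolyses the benzyl ether in one operation, while the aryl ethers and the non-benzylic C8–O bond are inert.

Step 8
Reactants: 16 ethyl 3-(4-{[(S)-1-(3,4-dimethoxyphenyl)-3-hydroxypropan-2-yl]oxy}-3-methoxyphenyl)propanoate
Product: 17 ligraminol D, (S)-3-(3,4-dimethoxyphenyl)-2-[4-(3-hydroxypropyl)-2-methoxyphenoxy]propan-1-ol
Conditions: LiAlH4, THF, 0 °C → rt
Reagents that add atoms: none
Why: Hydride reduction of the ester to the primary alcohol with LiAlH4 (the free hydroxyl rides along as its alkoxide) completes the 3-hydroxypropyl chain without affecting C8.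

Compound list
1 | 3,4-dimethoxyphenol | COc1ccc(O)cc1OC | starting material
2 | 3,4-dimethoxyphenyl trifluoromethanesulfonate | COc1ccc(OS(=O)(=O)C(F)(F)F)cc1OC | intermediate
3 | tributyltin hydride | CCCC[SnH](CCCC)CCCC | starting material
4 | benzyl chloromethyl ether | ClCOCc1ccccc1 | starting material
5 | tributylstannyllithium | CCCC[Sn]([Li])(CCCC)CCCC | intermediate
6 | tributyl[(benzyloxy)methyl]stannane | CCCC[Sn](CCCC)(CCCC)COCc1ccccc1 | intermediate
7 | vinylboronic acid pinacol ester | C=CB1OC(C)(C)C(C)(C)O1 | starting material
8 | benzyloxymethyllithium | [Li]COCc1ccccc1 | intermediate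
9 | lithium benzyloxymethyl(vinyl)pinacolatoborate | [Li+].C=C[B-]1(COCc2ccccc2)OC(C)(C)C(C)(C)O1 | intermediate
10 | pinacol (S)-[1-(benzyloxy)-3-(3,4-dimethoxyphenyl)propan-2-yl]boronate | COc1ccc(C[C@@H](COCc2ccccc2)B2OC(C)(C)C(C)(C)O2)cc1OC | intermediate
11 | (S)-1-(benzyloxy)-3-(3,4-dimethoxyphenyl)propan-2-ol | COc1ccc(C[C@@H](COCc2ccccc2)O)cc1OC | intermediate
12 | 4-fluoro-3-methoxybenzaldehyde | COc1cc(C=O)ccc1F | starting material
13 | 4-{[(S)-1-(benzyloxy)-3-(3,4-dimethoxyphenyl)propan-2-yl]oxy}-3-methoxybenzaldehyde | COc1ccc(C[C@@H](COCc2ccccc2)Oc2ccc(C=O)cc2OC)cc1OC | intermediate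
14 | triethyl phosphonoacetate | CCOC(=O)CP(=O)(OCC)OCC | starting material
15 | ethyl (E)-3-(4-{[(S)-1-(benzyloxy)-3-(3,4-dimethoxyphenyl)propan-2-yl]oxy}-3-methoxyphenyl)prop-2-enoate | COc1ccc(C[C@@H](COCc2ccccc2)Oc2ccc(/C=C/C(=O)OCC)cc2OC)cc1OC | intermediate
16 | ethyl 3-(4-{[(S)-1-(3,4-dimethoxyphenyl)-3-hydroxypropan-2-yl]oxy}-3-methoxyphenyl)propanoate | COc1ccc(C[C@@H](CO)Oc2ccc(CCC(=O)OCC)cc2OC)cc1OC | intermediate
17 | ligraminol D, (S)-3-(3,4-dimethoxyphenyl)-2-[4-(3-hydroxypropyl)-2-methoxyphenoxy]propan-1-ol | COc1ccc(C[C@@H](CO)Oc2ccc(CCCO)cc2OC)cc1OC | target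

Total step count: 8. Longest linear sequence: 7 steps (step 1 or step 2, then steps 3 to 8).

Steps most likely to fail

1. Step 3. The oxygen-bearing migrating carbon may shift too slowly, so that direct boron-to-palladium transfer or thermal breakdown of the borate takes over, and facial discrimination may be weaker than with plain alkyl groups. The fallback uses no metallate shift. It sets out from triflate 2 and comes back at alcohol 11, bypassing steps 3 and 4. Suzuki–Miyaura coupling of 2 with allylboronic acid pinacol ester (PdCl2(dppf), K3PO4, THF/H2O, 65 °C) should give 4-allyl-1,2-dimethoxybenzene F1. Epoxidation with mCPBA (CH2Cl2, NaHCO3, 0 °C) should give racemic 2-(3,4-dimethoxybenzyl)oxirane F2. Jacobsen hydrolytic kinetic resolution with (salen)Co(OAc), in the antipode that hydrolyses the (R)-epoxide, and 0.55 equiv H2O should leave (S)-2-(3,4-dimethoxybenzyl)oxirane F3. Opening of the epoxide at its terminal carbon with sodium benzyloxide in benzyl alcohol (60 °C) leaves the C8–O bond untouched and should give 11.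

2. Step 5. The alkoxide may add to the formyl group, or pass hydride to it, faster than it displaces fluoride from a ring that the ortho methoxy group makes only moderately electrophilic. The fallback sets out from alcohol 11 and comes back at aldehyde 13. The sodium alkoxide of 11 is arylated with 4-fluoro-3-methoxybenzonitrile (NaH, DMF, 0 → 60 °C), whose activating group is neither a hydride acceptor nor a site of reversible addition and so tolerates heating. This should give 4-{[(S)-1-(benzyloxy)-3-(3,4-dimethoxyphenyl)propan-2-yl]oxy}-3-methoxybenzonitrile F4. Partial reduction with iBu2AlH (toluene, −78 °C) and hydrolysis of the imine with dilute HCl then gives 13.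

3. Step 4. The four-coordinate boron intermediate may lose benzyloxide from C9 by β-elimination, which would give the allylarene and destroy the stereocentre. The fallback sets out from boronate 10 and comes back at alcohol 11. KHF2 (MeOH/H2O, rt) should convert 10 into potassium trifluoro[(S)-1-(benzyloxy)-3-(3,4-dimethoxyphenyl)propan-2-yl]borate F5, a salt class that is stable with a β-benzyloxy group. Oxidation with KHSO5 (as 2KHSO5·KHSO4·K2SO4, acetone/H2O, rt, minutes) then proceeds with retention on the acidic side, where base-induced elimination has no path.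

Further compounds
F1 | step 3 | 4-allyl-1,2-dimethoxybenzene | C=CCc1ccc(OC)c(OC)c1
F2 | step 3 | racemic 2-(3,4-dimethoxybenzyl)oxirane | COc1ccc(CC2CO2)cc1OC
F3 | step 3 | (S)-2-(3,4-dimethoxybenzyl)oxirane | COc1ccc(C[C@@H]2OC2)cc1OC
F4 | step 5 | 4-{[(S)-1-(benzyloxy)-3-(3,4-dimethoxyphenyl)propan-2-yl]oxy}-3-methoxybenzonitrile | COc1ccc(C[C@@H](COCc2ccccc2)Oc2ccc(C#N)cc2OC)cc1OC
F5 | step 4 | potassium trifluoro[(S)-1-(benzyloxy)-3-(3,4-dimethoxyphenyl)propan-2-yl]borate | [K+].COc1ccc(C[C@@H](COCc2ccccc2)[B-](F)(F)F)cc1OC
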